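Plan (eudesmane numbering; ring A = C1–C5 and C10, ring B = C5–C10).
Cuts, in retrosynthetic order: C11–O together with the C6=C7 shift (back to the 7(11)-en-8-one), the C3 ester C–O bond, the C3–O/C4–O pair (back to a 3-ene), C4–C15, then C7–C8, C5–C6 and C9–C10.
Enabling feature: in ring B the oxygenated C8 and C7, which carries the three-carbon C11 unit, are neighbours. A carbonyl-ene reaction between a C8 aldehyde hanging from C10 and a C7=C11 prenyl alkene hanging from C5 produces exactly this 1,2-pattern as it closes ring B.
Forward: ring A is bought as 3-methylcyclohexenone and receives vinyl at C10 and prenyl at C5. The vinyl group becomes the acetaldehyde arm and ring B closes in step 5. Ring A is then completed (C15, 3,4-diol, angelate) and the hydroperoxide is made last.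
Stereochemistry: C10 comes from ligand-controlled conjugate addition, C5 from equilibration to the trans-decalone while C4 is still a ketone, C4 from α-face osmylation anti to the C10 methyl, and C3 from axial hydride delivery to a 3-ketone. C7 and C8 are transient, and the Z alkene comes with angelic acid.

Key step: step 5

Remark: α/β refer to the usual drawing with the C10 methyl β. Compounds 7, 9 and 10 are expected as mixtures of C5 epimers and are drawn and listed as the 5αH epimer, because step 5 brings both epimers to the same compound.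
Remark: the sense of induction in step 1 is fixed by choosing the ligand enantiomer that gives (R)-4.

Step 1
Reactants: 1 3-methylcyclohex-2-en-1-one; 2 vinylmagnesium bromide
Product: 4 (R)-trimethyl[(3-methyl-3-vinylcyclohex-1-en-1-yl)oxy]silane, via dimethylaluminium enolate 3 (not isolated)
Conditions: 2, Me2AlCl, Et2O, 0 °C; then 1, Cu(O2CC4H3S) (10 mol %), Ph2P–N[CH(Me)(2-naphthyl)]2 (one enantiomer, 11 mol %), Et2O, −30 °C; then TMSOTf, −30 → 0 °C
Reagents that add atoms: vinylmagnesium bromide 2, C=C[Mg]Br; trimethylsilyl triflate, C[Si](C)(C)OS(=O)(=O)C(F)(F)F; dimethylaluminium chloride, C[Al](C)Cl (aluminium of 3 only)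
Why: Copper-catalysed asymmetric conjugate addition of an alkenylalane to a β-substituted cyclohexenone, in which the sp2 group is transferred in preference to methyl and the chiral aminophosphine decides the face of attack at C10 (creating the quaternary centre), followed by O-silylation, which stores the C4=C5 enolate regiochemistry needed in step 2.

Step 2
Reactants: 4 (R)-trimethyl[(3-methyl-3-vinylcyclohex-1-en-1-yl)oxy]silane; 5 prenyl bromide
Product: 7 (2R,3R)-3-methyl-2-(3-methylbut-2-en-1-yl)-3-vinylcyclohexan-1-one, via lithium enolate 6 (not isolated)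
Conditions: MeLi, THF, 0 °C; then DMPU, 5, −78 → 0 °C
Reagents that add atoms: prenyl bromide 5, CC(C)=CCBr; methyllithium, [Li]C (lithium of 6 only)
Why: Methyllithium cleaves the enol silane to the regiodefined lithium enolate, which the reactive allylic bromide alkylates on carbon at C5 (SN2 enolate alkylation) before proton exchange can move the enolate to C3; methyl and vinyl screen the two faces about equally, so C5 is left to be settled in step 5.

Step 3
Reactants: 7 (2R,3R)-3-methyl-2-(3-methylbut-2-en-1-yl)-3-vinylcyclohexan-1-one
Product: 9 (2R,3R)-3-(2-hydroxyethyl)-3-methyl-2-(3-methylbut-2-en-1-yl)cyclohexan-1-one, via catechol boronate 8 (not isolated)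
Conditions: catecholborane, RhCl(PPh3)3 (2 mol %), THF, 23 °C; then NaBO3·4H2O, THF/H2O, 23 °C
Reagents that add atoms: sodium perborate, [Na+].[O-]OB=O (oxygen at C8); catecholborane, B1Oc2ccccc2O1 (boronate of 8 only)
Why: Rhodium-catalysed hydroboration with catecholborane puts boron on the terminal carbon of the monosubstituted alkene much faster than the reagent reduces a ketone or touches a trisubstituted alkene, and perborate oxidation gives the primary alcohol without forming a stereocentre.

Step 4
Reactants: 9 (2R,3R)-3-(2-hydroxyethyl)-3-methyl-2-(3-methylbut-2-en-1-yl)cyclohexan-1-one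
Product: 10 2-[(1R,2R)-1-methyl-2-(3-methylbut-2-en-1-yl)-3-oxocyclohexyl]acetaldehyde (ring A keto aldehyde: C10 acetaldehyde arm, C5 prenyl group, C4 ketone)
Conditions: Dess–Martin periodinane, CH2Cl2, 0 → 23 °C
Reagents that add atoms: none
Why: Dess–Martin oxidation stops at the aldehyde under neutral, non-enolising conditions that leave the ketone, the prenyl alkene and C10 alone.

Step 5
Reactants: 10 2-[(1R,2R)-1-methyl-2-(3-methylbut-2-en-1-yl)-3-oxocyclohexyl]acetaldehyde
Product: 11 8α-hydroxy-15-noreudesm-11-en-4-one (trans-decalone; 5αH, 7β-isopropenyl, 8α-OH, 10β-methyl)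
Conditions: Al(OC6H3-2,6-Ph2)3 (10 mol %, from Me3Al and 2,6-diphenylphenol), toluene, −20 → 0 °C; then NaOMe (20 mol %), MeOH, 23 °C
Reagents that add atoms: none
Why: The bulky aluminium aryloxide binds the sterically open C8 aldehyde, C7 of the prenyl alkene attacks C8 and a hydrogen of a C11 methyl passes to the oxygen in one six-centre event (type 1 intramolecular carbonyl-ene reaction), which makes C7–C8 and leaves the 8-carbinol next to the 7-isopropenyl group. The closest known reaction is the citronellal-to-isopulegol cyclisation with the same class of catalyst, and 10 is likewise a 6-alkenal, here 3,3-disubstituted at C10, which favours folding. Ring B closes in the 6-exo mode with respect to both π bonds, since O and C11 stay outside the new six-membered ring. C7 and C8 are set by the chair transition state built on the diequatorial C6 and C9 arms of ring A, which places the isopropenyl group (7β) and the metal-bound oxygen (8α) equatorial; both centres are erased in step 8, so minor isomers converge. The step needs aldehyde-over-ketone selectivity, which is secured because the C4 ketone is the more hindered and less electrophilic carbonyl and has no alkene within reach of a five- or six-membered ene transition state, while the catalyst carries no proton or halide that could divert the reaction to a Prins path. The methoxide stage then equilibrates C5, the only stereocentre next to the ketone, to the trans-decalone with all ring B substituents equatorial (the behaviour of 5β-4-oxo steroids, which go over to the 5α series), so both C5 epimers of 10 end in 11.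

Step 6
Reactants: 11 8α-hydroxy-15-noreudesm-11-en-4-one
Product: 12 (E)-2,4,6-triisopropylbenzenesulfonylhydrazone of 11
Conditions: 2,4,6-iPr3C6H2SO2NHNH2, THF, 23 °C
Reagents that add atoms: 2,4,6-triisopropylbenzenesulfonyl hydrazide, CC(C)c1cc(C(C)C)c(S(=O)(=O)NN)c(C(C)C)c1
Why: Hydrazone condensation under near-neutral conditions leaves C5 untouched and places the sulfonamide nitrogen on the C3 side, away from tertiary C5, which is the geometry needed for syn-directed deprotonation at C3.

Step 7
Reactants: 12 (E)-2,4,6-triisopropylbenzenesulfonylhydrazone of 11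
Product: 14 eudesma-3,11-dien-8α-ol (5αH, 7β-isopropenyl, 10β-methyl), via vinyllithium alkoxide 13 (not isolated)
Conditions: n-BuLi (3.3 equiv), TMEDA, THF, −78 → 0 °C; then MeI, −78 → 0 °C
Reagents that add atoms: methyl iodide, CI; n-butyllithium, [Li]CCCC (lithium of 13 only)
Why: Shapiro reaction with alkylation: after OH and NH the third equivalent of base removes a C3 hydrogen, loss of sulfinate and N2 gives the C4 vinyllithium with the alkene fixed at C3=C4, and methyl iodide installs C15 without forming or touching a stereocentre.

Step 8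
Reactants: 14 eudesma-3,11-dien-8α-ol
Product: 16 eudesma-3,7(11)-dien-8-one (5αH, 10β-methyl), via deconjugated ketone 15 (not isolated)
Conditions: Dess–Martin periodinane, CH2Cl2, 0 °C; aqueous work-up; then DBU (30 mol %), CH2Cl2, 23 °C
Reagents that add atoms: none
Why: Dess–Martin oxidation erases C8 and DBU moves the β,γ-alkene into conjugation through the C7 dienolate (the isopulegone-to-pulegone isomerisation), erasing C7 and giving the more stable tetrasubstituted enone, while the isolated C3=C4 alkene and the non-acidic C5 are unaffected.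

Step 9
Reactants: 16 eudesma-3,7(11)-dien-8-one
Product: 17 3α,4α-dihydroxyeudesm-7(11)-en-8-one (4β-methyl)
Conditions: OsO4 (3 mol %), NMO, acetone/H2O, 0 → 23 °C
Reagents that add atoms: N-methylmorpholine N-oxide, C[N+]1([O-])CCOCC1; water, O
Why: Catalytic OsO4/NMO syn-dihydroxylation picks the electron-rich trisubstituted C3=C4 alkene over the electron-poor tetrasubstituted enone alkene and adds both oxygens from the α face, opposite the axial C10 methyl, which sets C4 (4α-OH, 4β-CH3) for good and C3 provisionally (3α-OH).

Step 10
Reactants: 17 3α,4α-dihydroxyeudesm-7(11)-en-8-one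
Product: 18 4α-hydroxyeudesm-7(11)-ene-3,8-dione
Conditions: IBX, DMSO, 23 °C
Reagents that add atoms: none
Why: IBX oxidises the secondary axial 3α-carbinol of a 1,2-diol to the α-ketol without C–C cleavage and cannot touch the tertiary C4 carbinol.

Step 11
Reactants: 18 4α-hydroxyeudesm-7(11)-ene-3,8-dione
Product: 19 3β,4α-dihydroxyeudesm-7(11)-en-8-one
Conditions: NaBH4, MeOH/CH2Cl2 (1:1), −78 °C
Reagents that add atoms: none
Why: At low temperature borohydride reduces the saturated, hydroxyl-activated C3 ketone far faster than the hindered conjugated C8 ketone, and hydride enters axially from the α face because the β face is blocked by the axial C4 and C10 methyls (the outcome known for 4,4-disubstituted 3-oxo terpenoids), giving the equatorial 3β-alcohol.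

Step 12
Reactants: 19 3β,4α-dihydroxyeudesm-7(11)-en-8-one; 20 angelic acid
Product: 22 3β-angeloyloxy-4α-hydroxyeudesm-7(11)-en-8-one, via mixed anhydride 21 (not isolated)
Conditions: 20, 2,4,6-Cl3C6H2COCl, Et3N, toluene, 23 °C; then 19, toluene, 80 °C (no DMAP)
Reagents that add atoms: angelic acid 20, C/C=C(/C)C(=O)O; 2,4,6-trichlorobenzoyl chloride, O=C(Cl)c1c(Cl)cc(Cl)cc1Cl (aroyl part of 21 only)
Why: Yamaguchi esterification acylates only the secondary 3β-hydroxyl (the tertiary C4 hydroxyl is inert) with retention at C3, and leaving out a nucleophilic amine catalyst avoids the addition–elimination path that turns angelates into tiglates.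

Step 13
Reactants: 22 3β-angeloyloxy-4α-hydroxyeudesm-7(11)-en-8-one
Product: 23 3β-angeloyloxy-4α-hydroxy-11-hydroperoxyeudesm-6-en-8-one, (3S,4S,5R,10R), the target
Conditions: O2, tetraphenylporphyrin (cat.), visible light, CH2Cl2, −20 °C
Reagents that add atoms: oxygen, O=O
Why: Schenck ene reaction: singlet oxygen takes the tetrasubstituted C7=C11 alkene of the s-cis enone (the angelate alkene is far less reactive), and the geminal selectivity of α,β-unsaturated carbonyl compounds directs O–O bonding to C11 and hydrogen abstraction to C6, the substituent geminal to the carbonyl on C7, giving the conjugated 6-en-8-one and the non-stereogenic C11 hydroperoxide without touching C5.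

Compound list
1 | 3-methylcyclohex-2-en-1-one | CC1=CC(=O)CCC1 | starting material
2 | vinylmagnesium bromide | C=C[Mg]Br | starting material
3 | dimethylaluminium (R)-3-methyl-3-vinylcyclohex-1-en-1-olate | C[Al](C)OC1=C[C@@](C)(C=C)CCC1 | intermediate
4 | (R)-trimethyl[(3-methyl-3-vinylcyclohex-1-en-1-yl)oxy]silane | C[Si](C)(C)OC1=C[C@@](C)(C=C)CCC1 | intermediate
5 | prenyl bromide (1-bromo-3-methylbut-2-ene) | CC(C)=CCBr | starting material
6 | lithium (R)-3-methyl-3-vinylcyclohex-1-en-1-olate | [Li]OC1=C[C@@](C)(C=C)CCC1 | intermediate
7 | (2R,3R)-3-methyl-2-(3-methylbut-2-en-1-yl)-3-vinylcyclohexan-1-one | O=C1CCC[C@](C)(C=C)[C@H]1CC=C(C)C | intermediate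
8 | catechol boronate of 7 (boron on the terminal carbon C8) | O=C1CCC[C@](C)(CCB2Oc3ccccc3O2)[C@H]1CC=C(C)C | intermediate
9 | (2R,3R)-3-(2-hydroxyethyl)-3-methyl-2-(3-methylbut-2-en-1-yl)cyclohexan-1-one | O=C1CCC[C@](C)(CCO)[C@H]1CC=C(C)C | intermediate
10 | 2-[(1R,2R)-1-methyl-2-(3-methylbut-2-en-1-yl)-3-oxocyclohexyl]acetaldehyde | O=C1CCC[C@](C)(CC=O)[C@H]1CC=C(C)C | intermediate
11 | 8α-hydroxy-15-noreudesm-11-en-4-one (5αH, 7β-isopropenyl, 10β-methyl) | O=C1CCC[C@]2(C)C[C@H](O)[C@@H](C(C)=C)C[C@@H]12 | intermediate
12 | (E)-2,4,6-triisopropylbenzenesulfonylhydrazone of 11 | CC(C)c1cc(C(C)C)c(S(=O)(=O)N/N=C2\CCC[C@]3(C)C[C@H](O)[C@@H](C(C)=C)C[C@@H]23)c(C(C)C)c1 | intermediate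
13 | C4 vinyllithium, C8 lithium alkoxide (15-noreudesma-3,11-diene core) | [Li]C1=CCC[C@]2(C)C[C@H](O[Li])[C@@H](C(C)=C)C[C@@H]12 | intermediate
14 | eudesma-3,11-dien-8α-ol | CC1=CCC[C@]2(C)C[C@H](O)[C@@H](C(C)=C)C[C@@H]12 | intermediate
15 | eudesma-3,11-dien-8-one | CC1=CCC[C@]2(C)CC(=O)[C@@H](C(C)=C)C[C@@H]12 | intermediate
16 | eudesma-3,7(11)-dien-8-one | CC1=CCC[C@]2(C)CC(=O)C(=C(C)C)C[C@@H]12 | intermediate
17 | 3α,4α-dihydroxyeudesm-7(11)-en-8-one | O[C@@H]1CC[C@]2(C)CC(=O)C(=C(C)C)C[C@H]2[C@]1(C)O | intermediate
18 | 4α-hydroxyeudesm-7(11)-ene-3,8-dione | O=C1CC[C@]2(C)CC(=O)C(=C(C)C)C[C@H]2[C@]1(C)O | intermediate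
19 | 3β,4α-dihydroxyeudesm-7(11)-en-8-one | O[C@H]1CC[C@]2(C)CC(=O)C(=C(C)C)C[C@H]2[C@]1(C)O | intermediate
20 | angelic acid, (Z)-2-methylbut-2-enoic acid | C/C=C(/C)C(=O)O | starting material
21 | angelic 2,4,6-trichlorobenzoic anhydride | C/C=C(/C)C(=O)OC(=O)c1c(Cl)cc(Cl)cc1Cl | intermediate
22 | 3β-angeloyloxy-4α-hydroxyeudesm-7(11)-en-8-one | C/C=C(/C)C(=O)O[C@H]1CC[C@]2(C)CC(=O)C(=C(C)C)C[C@H]2[C@]1(C)O | intermediate
23 | 3β-angeloyloxy-4α-hydroxy-11-hydroperoxyeudesm-6-en-8-one (CNP0161122.1) | C/C=C(/C)C(=O)O[C@H]1CC[C@]2(C)CC(=O)C(C(C)(C)OO)=C[C@H]2[C@]1(C)O | target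

Total step count: 13. Longest linear sequence: 13 steps (from 1 to 23). No protecting group is used.

Steps most likely to fail

Step 5. The catalyst may be tied up by the ketone and by the product alkoxide. It may also shuttle hydride between carbinol and carbonyl groups, so that the aldehyde is used up without ring closure. The fallback makes the same C7–C8 bond by a polar allylation. It sets out from 10, whose prenyl group is converted with NCS and catalytic PhSeCl in CH2Cl2 into the rearranged secondary allylic chloride F1. CrCl2 in THF (Nozaki–Hiyama allylation) then reduces the C–Cl bond. The allylmetal bonds through its γ-carbon C7 to the C8 aldehyde only, since ketones are not attacked, and this regenerates the isopropenyl group. After the same NaOMe equilibration the sequence comes back to the route at 11.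

Step 7. Trianion formation may stay incomplete, the vinyllithium may be protonated before it meets methyl iodide, or the C8 alkoxide may be methylated on oxygen. The fallback replaces the carbanion chemistry by cross-coupling and sets out from 11. TESCl and imidazole give the silyl ether F2. KN(SiMe3)2 followed by Comins' reagent gives the kinetic C3=C4 enol triflate F3. Fe(acac)3-catalysed Kumada coupling with MeMgBr gives the methylated silyl ether F4. HF·pyridine removes the silyl group, and the sequence comes back at 14.

Step 1. The risks are low enantioselectivity with the parent vinyl group, competing methyl transfer from aluminium, and incomplete silylation of the aluminium enolate. The fallback exchanges the roles of the two C10 substituents. LiC≡CSiMe3 is added to commercial 3-ethoxycyclohex-2-en-1-one, and acidic work-up gives the enynone F5. A 1,4-selective asymmetric conjugate addition of MeMgBr, catalysed by Cu(OTf)2 and a chiral N-heterocyclic carbene, sets C10. The magnesium enolate is alkylated in the same flask with prenyl bromide 5 (DMPU) to give the silylalkynyl ketone F6. K2CO3 in MeOH gives the terminal alkyne F7. Cy2BH followed by NaBO3·4H2O then converts the alkyne directly into the aldehyde. The fallback sets out from 5 and comes back at 10, bypassing steps 1 to 4.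

Further compounds
F1 | step 5 | (2R,3R)-2-(2-chloro-3-methylbut-3-en-1-yl)-3-methyl-3-(2-oxoethyl)cyclohexan-1-one (both C7 epimers) | O=C1CCC[C@](C)(CC=O)[C@H]1CC(Cl)C(C)=C
F2 | step 7 | 8α-(triethylsilyloxy)-15-noreudesm-11-en-4-one | O=C1CCC[C@]2(C)C[C@H](O[Si](CC)(CC)CC)[C@@H](C(C)=C)C[C@@H]12
F3 | step 7 | 8α-(triethylsilyloxy)-15-noreudesma-3,11-dien-4-yl trifluoromethanesulfonate | O=S(=O)(OC1=CCC[C@]2(C)C[C@H](O[Si](CC)(CC)CC)[C@@H](C(C)=C)C[C@@H]12)C(F)(F)F
F4 | step 7 | 8α-(triethylsilyloxy)eudesma-3,11-diene | CC1=CCC[C@]2(C)C[C@H](O[Si](CC)(CC)CC)[C@@H](C(C)=C)C[C@@H]12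
F5 | step 1 | 3-[(trimethylsilyl)ethynyl]cyclohex-2-en-1-one | C[Si](C)(C)C#CC1=CC(=O)CCC1
F6 | step 1 | (2R,3S)-3-methyl-2-(3-methylbut-2-en-1-yl)-3-[(trimethylsilyl)ethynyl]cyclohexan-1-one | O=C1CCC[C@](C)(C#C[Si](C)(C)C)[C@H]1CC=C(C)C
F7 | step 1 | (2R,3S)-3-ethynyl-3-methyl-2-(3-methylbut-2-en-1-yl)cyclohexan-1-one | O=C1CCC[C@](C)(C#C)[C@H]1CC=C(C)C
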